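The route cuts two neighbouring bonds on the benzene ring of the 2H-chromene (O1, C2, C3, C4, C4a, C5–C8, C8a): the C5–O bond and the C6–acyl bond. A C5≡C6 aryne inserts into the C–O bond of a carboxylate. The phenol oxygen and the ketone carbon therefore arrive together on adjacent carbons, and C8 is never exposed to an electrophile. The feature exploited is the C7 methoxy group beside C6. It polarises the aryne so that oxygen binds C5 and the carbanion, then the acyl group, ends at C6. The precursors are the 6-trimethylsilyl-5-triflyloxy chromene and dioxolane-masked benzoylacetic acid, used as its dry cesium salt.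

Key step: step 9

Assumption: the target is drawn as its diketo tautomer. It should equilibrate with the chelated enol form, which is the same compound for this route.

Step 1
Reactants: 1 phloroglucinol (benzene-1,3,5-triol); 2 3-methylbut-2-enoic acid
Product: 4 5,7-dihydroxy-2,2-dimethylchroman-4-one, via acyl enone 3 (not isolated)
Conditions: P2O5, MeSO3H, 70 °C
Reagents that add atoms: none
Why: Friedel–Crafts acylation of the threefold-symmetric phenol by the activated unsaturated acid gives enone 3, whose ortho hydroxyl closes the pyranone ring by 6-endo oxa-Michael addition, so no regiochemical question arises.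

Step 2
Reactants: 4 5,7-dihydroxy-2,2-dimethylchroman-4-one
Product: 5 5-hydroxy-7-methoxy-2,2-dimethylchroman-4-one
Conditions: Me2SO4 (1.0 equiv), K2CO3, acetone, reflux
Reagents that add atoms: dimethyl sulfate, COS(=O)(=O)OC
Why: Williamson-type O-methylation should pick the C7 hydroxyl, the more acidic vinylogous-acid site, because the C5 hydroxyl is held in a hydrogen bond to the C4 carbonyl and only one equivalent of the hard electrophile is offered.

Step 3
Reactants: 5 5-hydroxy-7-methoxy-2,2-dimethylchroman-4-one
Product: 7 7-methoxy-2,2-dimethyl-2H-chromen-5-ol, via chromane-4,5-diol 6 (not isolated)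
Conditions: NaBH4, THF–EtOH, 0 °C to rt; aq. NH4Cl; then crude 6, pyridinium p-toluenesulfonate (PPTS, cat.), toluene (dilute), 60 °C
Reagents that add atoms: none
Why: Borohydride reduction of 5-hydroxychroman-4-ones to the 4-ols is established for 5-hydroxyflavanones, and the racemic, triply oxygen-activated benzylic alcohol 6 should ionise under very weak acid and lose a C3 proton (E1 dehydration, the standard 2,2-dimethylchromene route), with dilution and the weak acid holding back cationic coupling to the electron-rich ring.

Step 4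
Reactants: 7 7-methoxy-2,2-dimethyl-2H-chromen-5-ol
Product: 8 7-methoxy-2,2-dimethyl-2H-chromen-5-yl isopropylcarbamate
Conditions: i-PrNCO, Et3N (cat.), CH2Cl2, rt
Reagents that add atoms: isopropyl isocyanate, CC(C)N=C=O
Why: Base-catalysed addition of the phenol to the isocyanate gives an N-monoalkyl O-aryl carbamate, a strong ortho-directing group chosen because it can later be removed with mild base instead of the acid or hydride that would endanger a C6 silane.

Step 5
Reactants: 8 7-methoxy-2,2-dimethyl-2H-chromen-5-yl isopropylcarbamate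
Product: 12 7-methoxy-2,2-dimethyl-6-(trimethylsilyl)-2H-chromen-5-yl isopropylcarbamate, via N-silyl carbamate 9 (not isolated), via aryllithium 10 (not isolated), via bis-silyl carbamate 11 (not isolated)
Conditions: TBSOTf (1.1 equiv), TMEDA, Et2O, 0 °C to rt; n-BuLi (2.2 equiv), TMEDA, −78 °C; TMSCl, −78 °C to rt; cold aq. NaHSO4 (brief)
Reagents that add atoms: chlorotrimethylsilane, C[Si](C)(C)Cl
Why: Directed ortho-metalation, in which temporary N-silylation masks the acidic N–H, the carbamate guides n-BuLi to C6 (its only free ortho position, further activated by the C7 methoxy group), TMSCl traps aryllithium 10 at −78 °C before carbamoyl migration can start, and the labile N–Si bond is hydrolysed on work-up.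

Step 6
Reactants: 12 7-methoxy-2,2-dimethyl-6-(trimethylsilyl)-2H-chromen-5-yl isopropylcarbamate
Product: 14 7-methoxy-2,2-dimethyl-6-(trimethylsilyl)-2H-chromen-5-yl trifluoromethanesulfonate, via silyl phenol 13 (not isolated)
Conditions: Et2NH, DBU, MeCN, 40 °C; then PhNTf2, rt
Reagents that add atoms: N-phenylbis(trifluoromethanesulfonimide), O=S(=O)(N(c1ccccc1)S(=O)(=O)C(F)(F)F)C(F)(F)F
Why: DBU removes the carbamate N–H and E1cB loss of isopropyl isocyanate (scavenged by Et2NH) frees the phenoxide of 13 without any acid that could protodesilylate C6, and PhNTf2 sulfonylates it in the same flask, the established carbamate-to-silyl-triflate sequence.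

Step 7
Reactants: 15 ethyl benzoylacetate
Product: 16 ethyl 2-(2-phenyl-1,3-dioxolan-2-yl)acetate
Conditions: HOCH2CH2OH, p-TsOH·H2O (cat.), toluene, Dean–Stark, reflux
Reagents that add atoms: ethylene glycol, OCCO
Why: Acid-catalysed ketalisation with azeotropic removal of water masks the aryl ketone of the β-keto ester, a known transformation of this substrate.

Step 8
Reactants: 16 ethyl 2-(2-phenyl-1,3-dioxolan-2-yl)acetate
Product: 17 2-(2-phenyl-1,3-dioxolan-2-yl)acetic acid
Conditions: LiOH, THF–H2O, rt; then cold 1 M HCl to pH 3–4, immediate extraction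
Reagents that add atoms: lithium hydroxide, [Li+].[OH-]
Why: Saponification leaves the base-stable ketal untouched, and brief cold acidification to a mild pH frees the acid without hydrolysis to the decarboxylation-prone β-keto acid.

Step 9
Reactants: 14 7-methoxy-2,2-dimethyl-6-(trimethylsilyl)-2H-chromen-5-yl trifluoromethanesulfonate; 17 2-(2-phenyl-1,3-dioxolan-2-yl)acetic acid
Product: 21 1-(5-hydroxy-7-methoxy-2,2-dimethyl-2H-chromen-6-yl)-2-(2-phenyl-1,3-dioxolan-2-yl)ethan-1-one, via cesium carboxylate 18 (not isolated), via aryne 19 (not isolated), via aryl anion 20 (not isolated)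
Conditions: 17 (2 equiv), Cs2CO3 (1 equiv), MeOH, rt, evaporate, dry (toluene azeotrope, vacuum); then 14 (1 equiv), CsF (3 equiv), THF, 125 °C, sealed tube; AcOH quench
Reagents that add atoms: none
Why: CsF removes the C6 silyl group and triflate departs from C5 to give aryne 19; the carboxylate oxygen of 18 bonds to C5, the resulting aryl anion 20 at C6 adds to its own ester carbonyl through a strained four-centre arrangement, and collapse of the C–O bond delivers the chelated phenoxide of 21, which AcOH protonates. This is the known aryne insertion into the C–O bond of carboxylic acids, in effect an anionic ortho-Fries acyl shift, which gives ortho-hydroxyaryl ketones with CsF in hot THF. No ring is closed and no stereocentre is formed. Regioselectivity is needed and comes from the C7 methoxy group: as in 3-methoxybenzyne its inductive pull widens the internal angle at the remote carbon C5 and stabilises charge at C6, which should outweigh the modest steric shielding of C5 by C4a. Chemoselectivity for acyl shift over protonation of 20 is secured by the preformed, dried cesium salt, by a solvent without acidic hydrogen and by slow aryne release from sparingly soluble CsF. The dioxolane prevents decarboxylation of the acid partner and leaves the new phenoxide no second carbonyl to condense with, and the excess of 18 lets it outcompete the product phenoxide and the C3=C4 alkene for the aryne.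

Step 10
Reactants: 21 1-(5-hydroxy-7-methoxy-2,2-dimethyl-2H-chromen-6-yl)-2-(2-phenyl-1,3-dioxolan-2-yl)ethan-1-one
Product: 22 1-(5-hydroxy-7-methoxy-2,2-dimethyl-2H-chromen-6-yl)-3-phenylpropane-1,3-dione
Conditions: PPTS (cat.), acetone–H2O, reflux
Reagents that add atoms: water, O
Why: Mild acid-catalysed ketal hydrolysis in a water-rich medium unmasks the benzoyl ketone, and the weak acid is chosen because ortho-hydroxyaryl 1,3-diketones need far stronger acid to cyclodehydrate and the chromene alkene tolerates it.

Compound list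
1 | phloroglucinol (benzene-1,3,5-triol) | Oc1cc(O)cc(O)c1 | starting material
2 | 3-methylbut-2-enoic acid | CC(C)=CC(O)=O | starting material
3 | 3-methyl-1-(2,4,6-trihydroxyphenyl)but-2-en-1-one | CC(C)=CC(=O)c1c(O)cc(O)cc1O | intermediate
4 | 5,7-dihydroxy-2,2-dimethylchroman-4-one | CC1(C)CC(=O)c2c(O)cc(O)cc2O1 | intermediate
5 | 5-hydroxy-7-methoxy-2,2-dimethylchroman-4-one | COc1cc(O)c2C(=O)CC(C)(C)Oc2c1 | intermediate
6 | 7-methoxy-2,2-dimethylchromane-4,5-diol (racemic at C4) | COc1cc(O)c2C(O)CC(C)(C)Oc2c1 | intermediate
7 | 7-methoxy-2,2-dimethyl-2H-chromen-5-ol | COc1cc(O)c2C=CC(C)(C)Oc2c1 | intermediate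
8 | 7-methoxy-2,2-dimethyl-2H-chromen-5-yl isopropylcarbamate | COc1cc(OC(=O)NC(C)C)c2C=CC(C)(C)Oc2c1 | intermediate
9 | 7-methoxy-2,2-dimethyl-2H-chromen-5-yl N-(tert-butyldimethylsilyl)-N-isopropylcarbamate | COc1cc(OC(=O)N(C(C)C)[Si](C)(C)C(C)(C)C)c2C=CC(C)(C)Oc2c1 | intermediate
10 | 6-lithio-7-methoxy-2,2-dimethyl-2H-chromen-5-yl N-(tert-butyldimethylsilyl)-N-isopropylcarbamate | COc1cc2OC(C)(C)C=Cc2c(OC(=O)N(C(C)C)[Si](C)(C)C(C)(C)C)c1[Li] | intermediate
11 | 7-methoxy-2,2-dimethyl-6-(trimethylsilyl)-2H-chromen-5-yl N-(tert-butyldimethylsilyl)-N-isopropylcarbamate | COc1cc2OC(C)(C)C=Cc2c(OC(=O)N(C(C)C)[Si](C)(C)C(C)(C)C)c1[Si](C)(C)C | intermediate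
12 | 7-methoxy-2,2-dimethyl-6-(trimethylsilyl)-2H-chromen-5-yl isopropylcarbamate | COc1cc2OC(C)(C)C=Cc2c(OC(=O)NC(C)C)c1[Si](C)(C)C | intermediate
13 | 7-methoxy-2,2-dimethyl-6-(trimethylsilyl)-2H-chromen-5-ol | COc1cc2OC(C)(C)C=Cc2c(O)c1[Si](C)(C)C | intermediate
14 | 7-methoxy-2,2-dimethyl-6-(trimethylsilyl)-2H-chromen-5-yl trifluoromethanesulfonate | COc1cc2OC(C)(C)C=Cc2c(OS(=O)(=O)C(F)(F)F)c1[Si](C)(C)C | intermediate
15 | ethyl benzoylacetate | CCOC(=O)CC(=O)c1ccccc1 | starting material
16 | ethyl 2-(2-phenyl-1,3-dioxolan-2-yl)acetate | CCOC(=O)CC1(c2ccccc2)OCCO1 | intermediate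
17 | 2-(2-phenyl-1,3-dioxolan-2-yl)acetic acid | OC(=O)CC1(c2ccccc2)OCCO1 | intermediate
18 | cesium 2-(2-phenyl-1,3-dioxolan-2-yl)acetate | [Cs+].[O-]C(=O)CC1(c2ccccc2)OCCO1 | intermediate
19 | 7-methoxy-2,2-dimethyl-5,6-didehydro-2H-chromene (C5≡C6 aryne) | COC1=CC2=C(C=CC(C)(C)O2)C#C1 | intermediate
20 | cesium 7-methoxy-2,2-dimethyl-5-{[(2-phenyl-1,3-dioxolan-2-yl)acetyl]oxy}-2H-chromen-6-ide | COc1cc2OC(C)(C)C=Cc2c(OC(=O)CC2(c3ccccc3)OCCO2)[c-]1.[Cs+] | intermediate
21 | 1-(5-hydroxy-7-methoxy-2,2-dimethyl-2H-chromen-6-yl)-2-(2-phenyl-1,3-dioxolan-2-yl)ethan-1-one | COc1cc2OC(C)(C)C=Cc2c(O)c1C(=O)CC1(c2ccccc2)OCCO1 | intermediate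
22 | 1-(5-hydroxy-7-methoxy-2,2-dimethyl-2H-chromen-6-yl)-3-phenylpropane-1,3-dione | COc1cc2c(c(O)c1C(=O)CC(=O)c1ccccc1)C=CC(C)(C)O2 | target

Total step count: 10.
Longest linear sequence: 8 (steps 1–6, 9, 10). The acid branch (steps 7 and 8) joins at step 9.

Steps most likely to fail

**Step 9 (key step).**
- The aryl anion may be quenched before the acyl shift. The proton could be adventitious or could come by internal transfer from the α-methylene of its own ester. Either way the reaction would stop at plain O-arylation.
- Long heating with fluoride may open the dioxolane by β-elimination and let the phenoxide close a pyranone ring.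
- The aryne may be intercepted by product phenoxide or by the C3=C4 alkene of a second molecule.
- Fallback from 8 and 17, returning at 21: the same C6 carbanion is made by metalation instead of through an aryne. Acid 17 is converted with 1,1'-carbonyldiimidazole and MeNH(OMe)·HCl into N-methoxy-N-methyl-2-(2-phenyl-1,3-dioxolan-2-yl)acetamide F1. Carbamate 8 is N-silylated and lithiated as in step 5 to aryllithium 10. This is acylated by F1 at −78 °C (Weinreb-type ketone synthesis) to the N-silyl keto carbamate F2. The cold NaHSO4 work-up should give the keto carbamate F3. Et2NH/DBU in MeCN then removes the carbamoyl group to give 21.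

**Step 5.**
- Metalation may stray to C8 between the two ether oxygens or to the vinylic C4 position.
- n-BuLi may add across C3=C4.
- The carbamoyl group may migrate if the anion warms.
- The new silyl group may be lost by ipso-protonation during the acidic work-up.
- Fallback from 7, returning at 14: halogenation followed by retro-Brook silyl transfer replaces the directed metalation and bypasses steps 4–6. Amine-catalysed ortho-bromination (NBS, cat. i-Pr2NH, CH2Cl2, low temperature) should give 6-bromo-7-methoxy-2,2-dimethyl-2H-chromen-5-ol F4. Hexamethyldisilazane in hot THF gives its trimethylsilyl ether F5. n-BuLi in THF at −78 °C effects bromine–lithium exchange to the aryllithium F6. An O-to-C silyl shift in F6 gives the lithium phenoxide of 13, and Tf2O added to the same flask gives 14.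

**Step 10.**
- Hydrolysis may be sluggish because the β-carbonyl destabilises the oxocarbenium ion.
- If the reaction is forced with stronger acid, the C5 hydroxyl may attack the unmasked carbon and lose water (cyclodehydration), or the chromene alkene may undergo cationic oligomerisation.
- Fallback from 14, returning at 22: the ketal and the acidic unmasking are avoided altogether. Triflate 14 with dry CsOAc and CsF in THF at 125 °C (via aryne 19) should give 1-(5-hydroxy-7-methoxy-2,2-dimethyl-2H-chromen-6-yl)ethan-1-one F7. BzCl, pyridine and cat. DMAP give 6-acetyl-7-methoxy-2,2-dimethyl-2H-chromen-5-yl benzoate F8. A Baker–Venkataraman rearrangement (KOt-Bu, THF, 0 °C to rt, then AcOH) moves the benzoyl group from oxygen to the acetyl carbon and gives 22.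

Further compounds
F1 | step 9 | N-methoxy-N-methyl-2-(2-phenyl-1,3-dioxolan-2-yl)acetamide | CON(C)C(=O)CC1(c2ccccc2)OCCO1
F2 | step 9 | 7-methoxy-2,2-dimethyl-6-[(2-phenyl-1,3-dioxolan-2-yl)acetyl]-2H-chromen-5-yl N-(tert-butyldimethylsilyl)-N-isopropylcarbamate | COc1cc2OC(C)(C)C=Cc2c(OC(=O)N(C(C)C)[Si](C)(C)C(C)(C)C)c1C(=O)CC1(c2ccccc2)OCCO1
F3 | step 9 | 7-methoxy-2,2-dimethyl-6-[(2-phenyl-1,3-dioxolan-2-yl)acetyl]-2H-chromen-5-yl isopropylcarbamate | COc1cc2OC(C)(C)C=Cc2c(OC(=O)NC(C)C)c1C(=O)CC1(c2ccccc2)OCCO1
F4 | step 5 | 6-bromo-7-methoxy-2,2-dimethyl-2H-chromen-5-ol | COc1cc2OC(C)(C)C=Cc2c(O)c1Br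
F5 | step 5 | [(6-bromo-7-methoxy-2,2-dimethyl-2H-chromen-5-yl)oxy]trimethylsilane | COc1cc2OC(C)(C)C=Cc2c(O[Si](C)(C)C)c1Br
F6 | step 5 | [(6-lithio-7-methoxy-2,2-dimethyl-2H-chromen-5-yl)oxy]trimethylsilane | COc1cc2OC(C)(C)C=Cc2c(O[Si](C)(C)C)c1[Li]
F7 | step 10 | 1-(5-hydroxy-7-methoxy-2,2-dimethyl-2H-chromen-6-yl)ethan-1-one | COc1cc2OC(C)(C)C=Cc2c(O)c1C(C)=O
F8 | step 10 | 6-acetyl-7-methoxy-2,2-dimethyl-2H-chromen-5-yl benzoate | COc1cc2OC(C)(C)C=Cc2c(OC(=O)c2ccccc2)c1C(C)=O
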